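**Plan**

- Retrosynthesis: (a) remove twelve O-benzyl, three O-acetyl and two C8–Br groups; (b) cut the upper interflavan bond C4(top)–C8(middle); (c) cut O1–C2 and C3–C4 of ring C of the middle unit in one stroke, a retro-hetero-Diels–Alder that leaves an ortho-quinone methide and an (E)-enol acetate; (d) cut C4–C4a of the methide precursor into a ring A phenol and a C6-formyl bottom unit.
- Enabling feature: ring A of the middle unit is a phloroglucinol ring whose O1–C8a=C4a–C4 array is an ortho-hydroxybenzyl unit. With C4 carrying a second trioxygenated aryl (C6 of the bottom unit) it should ionise under weak acid to an ortho-quinone methide, and the para-oxygenated ring B on C2 polarises the C2=C3 partner in the styrene sense.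
- Forward: (+)-catechin gives the bottom unit (C8 blocked by Br, C6 formylated); ortho-hydroxyalkylation of 3,5-bis(benzyloxy)phenol gives the benzhydrol; the [4+2] step builds ring C of the middle unit and with it the 4→6 junction; a bromine-capped catechin C4 electrophile is joined to C8 of the new unit; deacetylation and hydrogenolysis finish.
- Stereochemistry: top and bottom units come from (+)-catechin (2R,3S). In the middle unit the C2/C3 trans relation comes from the (E)-alkene, C4 from the endo transition state, and the absolute sense from a chiral phosphoric acid. The upper C4 (α) comes from 3-acetoxy participation.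

Key step: step 9

Assumption: one antipode of the phosphoric acid, not assigned in advance, delivers 13 to the face of 14 that gives the (2R,3S)-configured middle unit; the sense of induction is to be checked on small scale.

**Step 1**
Reactants: 1 (+)-catechin
Product: 2 5,7,3',4'-tetra-O-benzyl-(+)-catechin
Conditions: BnBr (4.4 equiv), K2CO3, DMF, 0 °C → rt
Reagents that add atoms: benzyl bromide BrCc1ccccc1
Why: Williamson etherification; the four phenols are far more acidic than the C3 alcohol, so K2CO3 should benzylate only them, and no stereocenter is touched.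

**Step 2**
Reactants: 2 5,7,3',4'-tetra-O-benzyl-(+)-catechin
Product: 3 8-bromo-5,7,3',4'-tetra-O-benzyl-(+)-catechin
Conditions: NBS (1.0 equiv), CH2Cl2, −78 °C → rt
Reagents that add atoms: N-bromosuccinimide O=C1CCC(=O)N1Br
Why: Electrophilic aromatic bromination; C8 of ring A, flanked by O1 and only one benzyloxy group, is the most accessible and most nucleophilic carbon, so the bromide should form there and leave C6 as the only free ring A position.

**Step 3**
Reactants: 3 8-bromo-5,7,3',4'-tetra-O-benzyl-(+)-catechin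
Product: 4 3-O-acetyl-8-bromo-5,7,3',4'-tetra-O-benzyl-(+)-catechin
Conditions: Ac2O, pyridine, DMAP (cat.), CH2Cl2, rt
Reagents that add atoms: acetic anhydride CC(=O)OC(C)=O
Why: DMAP-catalysed acylation of the secondary alcohol, which masks it against the Vilsmeier reagent and the Grignard base of the next two steps.

**Step 4**
Reactants: 4 3-O-acetyl-8-bromo-5,7,3',4'-tetra-O-benzyl-(+)-catechin
Product: 6 3-O-acetyl-8-bromo-6-formyl-5,7,3',4'-tetra-O-benzyl-(+)-catechin, via aryl iminium chloride 5 (not isolated)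
Conditions: POCl3, DMF, 0 → 70 °C; then aq NaOAc, rt
Reagents that add atoms: N,N-dimethylformamide CN(C)C=O; water O
Why: Vilsmeier–Haack formylation; the chloroiminium ion should attack the only unsubstituted carbon of the trioxygenated ring A (C6), ring B being far less nucleophilic, and the iminium salt is hydrolysed on work-up.

**Step 5**
Reactants: 7 3,5-bis(benzyloxy)phenol; 6 3-O-acetyl-8-bromo-6-formyl-5,7,3',4'-tetra-O-benzyl-(+)-catechin
Product: 9 [3-O-acetyl-8-bromo-5,7,3',4'-tetra-O-benzylcatechin-6-yl][2,4-bis(benzyloxy)-6-hydroxyphenyl]methanol (both carbinol epimers), via bromomagnesium phenoxide 8 (not isolated)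
Conditions: 7 (2 equiv), EtMgBr (1.9 equiv), Et2O, 0 °C; solvent exchange to toluene; 6, rt; pH 7 buffer; Et3N-deactivated SiO2
Reagents that add atoms: none
Why: Ortho-specific hydroxyalkylation of a bromomagnesium phenoxide in a non-coordinating solvent; magnesium binds phenoxide and aldehyde and should deliver the carbonyl carbon to an ortho carbon (the two are equivalent) through a six-membered transition state, and the carbinol configuration is irrelevant because it is lost in step 9.

**Step 6**
Reactants: 10 3,4-bis(benzyloxy)benzaldehyde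
Product: 11 (E)-2-[3,4-bis(benzyloxy)styryl]-4,4,5,5-tetramethyl-1,3,2-dioxaborolane
Conditions: CH2(Bpin)2, lithium 2,2,6,6-tetramethylpiperidide (from the amine and n-BuLi), THF, 0 °C; then 10, −78 °C → rt
Reagents that add atoms: bis[(pinacolato)boryl]methane CC1(C)OB(CB2OC(C)(C)C(C)(C)O2)OC1(C)C
Why: Boron–Wittig olefination; the α-boryl carbanion adds to the aldehyde and syn-elimination of the borate should give the (E)-alkenylboronate, fixing the geometry that becomes the 2,3-trans relation.

**Step 7**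
Reactants: 11 (E)-2-[3,4-bis(benzyloxy)styryl]-4,4,5,5-tetramethyl-1,3,2-dioxaborolane
Product: 12 potassium (E)-[3,4-bis(benzyloxy)styryl]trifluoroborate
Conditions: KHF2 (aq), MeOH, rt
Reagents that add atoms: potassium hydrogen difluoride [K+].F[H-]F
Why: Standard conversion of a pinacol boronate into the trifluoroborate, the form that transmetallates cleanly to copper; the alkene geometry is not touched.

**Step 8**
Reactants: 12 potassium (E)-[3,4-bis(benzyloxy)styryl]trifluoroborate
Product: 13 (E)-2-[3,4-bis(benzyloxy)phenyl]ethenyl acetate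
Conditions: AcOH, CuBr (10 mol %), DMAP, 4 Å MS, O2 (1 atm), MeCN, 40 °C
Reagents that add atoms: acetic acid CC(O)=O
Why: Chan–Lam-type oxidative C–O coupling of an alkenyltrifluoroborate with a carboxylic acid; transmetallation to copper and reductive elimination from a trivalent copper carboxylate proceed with retention, so the (E)-enol acetate should result.

**Step 9**
Reactants: 9 [3-O-acetyl-8-bromo-5,7,3',4'-tetra-O-benzylcatechin-6-yl][2,4-bis(benzyloxy)-6-hydroxyphenyl]methanol; 13 (E)-2-[3,4-bis(benzyloxy)phenyl]ethenyl acetate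
Product: 15 3-O-acetyl-5,7,3',4'-tetra-O-benzylcatechin-(4α→6)-3-O-acetyl-8-bromo-5,7,3',4'-tetra-O-benzylcatechin, via ortho-quinone methide 14 (not isolated)
Conditions: TRIP [3,3'-bis(2,4,6-triisopropylphenyl)-1,1'-binaphthyl-2,2'-diyl hydrogen phosphate] (10 mol %, antipode chosen for the (2R,3S) middle unit), 13 (3 equiv), 5 Å MS, CH2Cl2, −20 °C → rt, slow addition of 9
Reagents that add atoms: none
Why: Proposed new method: the acid dehydrates 9 to the ortho-quinone methide 14 (heterodiene O1–C8a=C4a–C4 of the future middle unit, hydrogen-bonded or ion-paired to the phosphate), which should add across the C2=C3 bond of 13 in an inverse-electron-demand, asynchronous hetero-Diels–Alder reaction in which C3–C4 bonding leads and O1–C2 closure follows. The closest known reaction type is the chiral-phosphoric-acid-catalysed [4+2] cycloaddition of ortho-quinone methides from ortho-hydroxybenzhydrols with styrenes, enol ethers and vinyl sulfides; new is the β-acetoxystyrene partner, which must react with styrene-type and not enol-type regiochemistry. Ring C of the middle unit (O1, C2, C3, C4, C4a, C8a) is closed in an intermolecular [4+2] mode on the existing ring A. C2 and C3 take their trans relation from the (E)-alkene by suprafacial addition (backed by acetoxonium participation if closure becomes stepwise), C4 takes its trans relation to C3 and cis relation to C2 from the transition state with the ring B aryl endo and the acetoxy group exo on the (E)-methide, which leads to the all-equatorial flavan, and the absolute configuration (C2 R, C3 S, C4 aryl α) is set by the chiral phosphate bound at O1, which shields one face of the planar methide, the distant bottom-unit stereocenters only making the two facial products separable diastereomers. The step needs regioselectivity (C4 to the acetoxy-bearing carbon, O1 to the benzylic carbon) and chemoselectivity against Friedel–Crafts capture of 14: the 4-benzyloxy group of ring B makes the acetoxy-bearing carbon the nucleophilic terminus and stabilises the charge developing at C2, the acetyl group attenuates the enol oxygen, the 5,7-dioxygenation of ring A and the trioxygenated aryl on C4 let 14 form under a weak acid, and the bottom unit has no free ring A carbon because C8 carries bromine.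

**Step 10**
Reactants: 3 8-bromo-5,7,3',4'-tetra-O-benzyl-(+)-catechin
Product: 16 8-bromo-4β-(2-ethoxyethoxy)-5,7,3',4'-tetra-O-benzyl-(+)-catechin
Conditions: DDQ, 2-ethoxyethanol, CH2Cl2, rt
Reagents that add atoms: 2-ethoxyethanol CCOCCO
Why: Benzylic oxidation with DDQ; hydride abstraction from C4 is assisted by the ring A oxygens and the alcohol should trap the cation anti to the C2 aryl group, a configuration that does not matter because C4 is ionised again in step 12.

**Step 11**
Reactants: 16 8-bromo-4β-(2-ethoxyethoxy)-5,7,3',4'-tetra-O-benzyl-(+)-catechin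
Product: 17 3-O-acetyl-8-bromo-4β-(2-ethoxyethoxy)-5,7,3',4'-tetra-O-benzyl-(+)-catechin
Conditions: Ac2O, pyridine, DMAP (cat.), CH2Cl2, rt
Reagents that add atoms: acetic anhydride CC(=O)OC(C)=O
Why: Standard acylation; the acetate is needed as the participating group that directs the C4 configuration in step 12.

**Step 12**
Reactants: 15 3-O-acetyl-5,7,3',4'-tetra-O-benzylcatechin-(4α→6)-3-O-acetyl-8-bromo-5,7,3',4'-tetra-O-benzylcatechin; 17 3-O-acetyl-8-bromo-4β-(2-ethoxyethoxy)-5,7,3',4'-tetra-O-benzyl-(+)-catechin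
Product: 18 3-O-acetyl-8-bromo-5,7,3',4'-tetra-O-benzylcatechin-(4α→8)-3-O-acetyl-5,7,3',4'-tetra-O-benzylcatechin-(4α→6)-3-O-acetyl-8-bromo-5,7,3',4'-tetra-O-benzylcatechin
Conditions: TMSOTf (cat.), 15 (1.2 equiv), CH2Cl2, −78 → −40 °C; aq NaHCO3
Reagents that add atoms: none
Why: Lewis-acid-mediated Friedel–Crafts condensation of a flavan-4-yl cation with a flavan nucleophile; the 3-acetoxy group bridges the β face so the arene should add from the α face (3,4-trans), C8 of the upper unit of 15 (flanked by O1 and one benzyloxy group) is the most nucleophilic free carbon while C6 sits between two benzyloxy groups, and the bromine at C8 of 17 suppresses self-condensation.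

**Step 13**
Reactants: 18 tri-O-acetyl dibromo dodeca-O-benzyl trimer
Product: 19 8-bromo-5,7,3',4'-tetra-O-benzylcatechin-(4α→8)-5,7,3',4'-tetra-O-benzylcatechin-(4α→6)-8-bromo-5,7,3',4'-tetra-O-benzylcatechin
Conditions: NaOMe (cat.), MeOH/THF, rt → 40 °C
Reagents that add atoms: none
Why: Zemplén transesterification should remove the three secondary acetates while benzyl ethers and aryl bromides are inert, and with all phenols still protected no base-induced epimerisation at C2 can occur.

**Step 14**
Reactants: 19 dibromo dodeca-O-benzyl trimer triol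
Product: 20 catechin-(4α→8)-catechin-(4α→6)-catechin (CNP0178679.4)
Conditions: H2 (1 atm), Pd(OH)2/C, Et3N (2.2 equiv), THF/MeOH/H2O, rt
Reagents that add atoms: none
Why: Catalytic hydrogenolysis should cleave the twelve benzyl ethers and, with Et3N as HBr scavenger, both aryl C–Br bonds, while the C2–O1 and C4–aryl bonds of flavans are expected to survive these mild conditions.

**Compound list**

1 | (+)-catechin, (2R,3S) | Oc1cc(O)c2c(c1)O[C@H](c1ccc(O)c(O)c1)[C@@H](O)C2 | starting material
2 | 5,7,3',4'-tetra-O-benzyl-(+)-catechin | c1ccccc1COc1cc(OCc2ccccc2)c2c(c1)O[C@H](c1ccc(OCc3ccccc3)c(OCc3ccccc3)c1)[C@@H](O)C2 | intermediate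
3 | 8-bromo-5,7,3',4'-tetra-O-benzyl-(+)-catechin | c1ccccc1COc1cc(OCc2ccccc2)c2c(c1Br)O[C@H](c1ccc(OCc3ccccc3)c(OCc3ccccc3)c1)[C@@H](O)C2 | intermediate
4 | 3-O-acetyl-8-bromo-5,7,3',4'-tetra-O-benzyl-(+)-catechin | c1ccccc1COc1cc(OCc2ccccc2)c2c(c1Br)O[C@H](c1ccc(OCc3ccccc3)c(OCc3ccccc3)c1)[C@@H](OC(C)=O)C2 | intermediate
5 | C6 (dimethyliminio)methyl derivative of 4, chloride salt | c1ccccc1COc1c(C=[N+](C)C)c(OCc2ccccc2)c2c(c1Br)O[C@H](c1ccc(OCc3ccccc3)c(OCc3ccccc3)c1)[C@@H](OC(C)=O)C2.[Cl-] | intermediate (not isolated)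
6 | 3-O-acetyl-8-bromo-6-formyl-5,7,3',4'-tetra-O-benzyl-(+)-catechin | c1ccccc1COc1c(C=O)c(OCc2ccccc2)c2c(c1Br)O[C@H](c1ccc(OCc3ccccc3)c(OCc3ccccc3)c1)[C@@H](OC(C)=O)C2 | intermediate
7 | 3,5-bis(benzyloxy)phenol | Oc1cc(OCc2ccccc2)cc(OCc2ccccc2)c1 | starting material
8 | bromomagnesium 3,5-bis(benzyloxy)phenoxide | Br[Mg]Oc1cc(OCc2ccccc2)cc(OCc2ccccc2)c1 | intermediate (not isolated)
9 | [3-O-acetyl-8-bromo-5,7,3',4'-tetra-O-benzylcatechin-6-yl][2,4-bis(benzyloxy)-6-hydroxyphenyl]methanol, both carbinol epimers, flavan centers 2R,3S | OC(c1c(O)cc(OCc2ccccc2)cc1OCc1ccccc1)c1c(OCc3ccccc3)c(Br)c2c(c1OCc1ccccc1)C[C@H](OC(C)=O)[C@@H](c1ccc(OCc3ccccc3)c(OCc3ccccc3)c1)O2 | intermediate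
10 | 3,4-bis(benzyloxy)benzaldehyde | O=Cc1ccc(OCc2ccccc2)c(OCc2ccccc2)c1 | starting material
11 | (E)-2-[3,4-bis(benzyloxy)styryl]-4,4,5,5-tetramethyl-1,3,2-dioxaborolane | CC1(C)OB(/C=C/c2ccc(OCc3ccccc3)c(OCc3ccccc3)c2)OC1(C)C | intermediate
12 | potassium (E)-[3,4-bis(benzyloxy)styryl]trifluoroborate | [K+].F[B-](F)(F)/C=C/c1ccc(OCc2ccccc2)c(OCc2ccccc2)c1 | intermediate
13 | (E)-2-[3,4-bis(benzyloxy)phenyl]ethenyl acetate | CC(=O)O/C=C/c1ccc(OCc2ccccc2)c(OCc2ccccc2)c1 | intermediate
14 | (E)-ortho-quinone methide: 3,5-bis(benzyloxy)-6-[(3-O-acetyl-8-bromo-5,7,3',4'-tetra-O-benzylcatechin-6-yl)methylidene]cyclohexa-2,4-dien-1-one | O=C1C=C(OCc2ccccc2)C=C(OCc2ccccc2)/C1=C\c1c(OCc3ccccc3)c(Br)c2c(c1OCc1ccccc1)C[C@H](OC(C)=O)[C@@H](c1ccc(OCc3ccccc3)c(OCc3ccccc3)c1)O2 | intermediate (not isolated)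
15 | 3-O-acetyl-5,7,3',4'-tetra-O-benzylcatechin-(4α→6)-3-O-acetyl-8-bromo-5,7,3',4'-tetra-O-benzylcatechin (upper unit 2R,3S, C4 aryl α, 2,3-trans-3,4-trans; lower unit 2R,3S) | c1ccccc1COc1cc(OCc2ccccc2)c2c(c1)O[C@H](c1ccc(OCc3ccccc3)c(OCc3ccccc3)c1)[C@@H](OC(C)=O)[C@@H]2c1c(OCc3ccccc3)c(Br)c2c(c1OCc1ccccc1)C[C@H](OC(C)=O)[C@@H](c1ccc(OCc3ccccc3)c(OCc3ccccc3)c1)O2 | intermediate
16 | 8-bromo-4β-(2-ethoxyethoxy)-5,7,3',4'-tetra-O-benzyl-(+)-catechin (3,4-cis) | c1ccccc1COc1cc(OCc2ccccc2)c2c(c1Br)O[C@H](c1ccc(OCc3ccccc3)c(OCc3ccccc3)c1)[C@@H](O)[C@H]2OCCOCC | intermediate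
17 | 3-O-acetyl-8-bromo-4β-(2-ethoxyethoxy)-5,7,3',4'-tetra-O-benzyl-(+)-catechin | c1ccccc1COc1cc(OCc2ccccc2)c2c(c1Br)O[C@H](c1ccc(OCc3ccccc3)c(OCc3ccccc3)c1)[C@@H](OC(C)=O)[C@H]2OCCOCC | intermediate
18 | 3-O-acetyl-8-bromo-tetra-O-benzylcatechin-(4α→8)-3-O-acetyl-tetra-O-benzylcatechin-(4α→6)-3-O-acetyl-8-bromo-tetra-O-benzylcatechin | c1ccccc1COc1cc(OCc2ccccc2)c2c(c1Br)O[C@H](c1ccc(OCc3ccccc3)c(OCc3ccccc3)c1)[C@@H](OC(C)=O)[C@@H]2c1c(OCc3ccccc3)cc(OCc3ccccc3)c2c1O[C@H](c1ccc(OCc3ccccc3)c(OCc3ccccc3)c1)[C@@H](OC(C)=O)[C@@H]2c1c(OCc3ccccc3)c(Br)c2c(c1OCc1ccccc1)C[C@H](OC(C)=O)[C@@H](c1ccc(OCc3ccccc3)c(OCc3ccccc3)c1)O2 | intermediate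
19 | 8-bromo-tetra-O-benzylcatechin-(4α→8)-tetra-O-benzylcatechin-(4α→6)-8-bromo-tetra-O-benzylcatechin (three free C3 hydroxyls) | c1ccccc1COc1cc(OCc2ccccc2)c2c(c1Br)O[C@H](c1ccc(OCc3ccccc3)c(OCc3ccccc3)c1)[C@@H](O)[C@@H]2c1c(OCc3ccccc3)cc(OCc3ccccc3)c2c1O[C@H](c1ccc(OCc3ccccc3)c(OCc3ccccc3)c1)[C@@H](O)[C@@H]2c1c(OCc3ccccc3)c(Br)c2c(c1OCc1ccccc1)C[C@H](O)[C@@H](c1ccc(OCc3ccccc3)c(OCc3ccccc3)c1)O2 | intermediate
20 | catechin-(4α→8)-catechin-(4α→6)-catechin (CNP0178679.4) | Oc1cc(O)c2c(c1)O[C@H](c1ccc(O)c(O)c1)[C@@H](O)[C@@H]2c1c(O)cc(O)c2c1O[C@H](c1ccc(O)c(O)c1)[C@@H](O)[C@@H]2c1c(O)cc2c(c1O)C[C@H](O)[C@@H](c1ccc(O)c(O)c1)O2 | target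

**Totals**

Total step count: 14. Longest linear sequence: 9 steps (steps 1, 2, 3, 4, 5, 9, 12, 13, 14).

**Steps most likely to fail**

Step 9 (the key step). What may go wrong: addition of the dienophile in the enol sense (C4 bonding to the benzylic carbon), low facial discrimination by the catalyst on a methide that carries a doubly ortho-substituted aryl, or consumption of the methide by arylation. The fallback uses known chemistry, sets out from 2 and 4 and comes back at 15. DDQ oxidation of 2 in the presence of 2-ethoxyethanol should give 4β-(2-ethoxyethoxy)-5,7,3',4'-tetra-O-benzyl-(+)-catechin F1. Acetylation gives 3-O-acetyl-4β-(2-ethoxyethoxy)-5,7,3',4'-tetra-O-benzyl-(+)-catechin F2. TMSOTf-mediated Friedel–Crafts condensation of F2 with an excess of 4 (CH2Cl2, −78 °C) should then engage C6 of 4, its only free ring A carbon, from the α face under 3-acetoxy participation and deliver 15.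

Step 5. What may go wrong: the phenoxide addition to the doubly ortho-substituted, electron-rich aldehyde stalls or reverts, or the adduct ionises on magnesium and arylates a second phenoxide. The fallback sets out from 7 and 6 and comes back at 9. It replaces the carbonyl addition by a boron-templated dehydrative condensation: 7, 6 and PhB(OH)2 with catalytic propionic acid in toluene under azeotropic removal of water should give 4-(3-O-acetyl-8-bromo-5,7,3',4'-tetra-O-benzylcatechin-6-yl)-5,7-bis(benzyloxy)-2-phenyl-4H-1,3,2-benzodioxaborin F3, in which the new carbinol is locked in a cyclic boronate and cannot ionise. Cleavage of the boron with H2O2 in THF then releases 9.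

Step 4. What may go wrong: the bulky chloroiminium electrophile fails to engage the bromine-deactivated C6 between two benzyloxy groups, or substitution strays to ring B. The fallback sets out from 4 and comes back at 6. Iodination of 4 with N-iodosuccinimide and catalytic CF3CO2H should place the small iodine electrophile at C6 and give 3-O-acetyl-8-bromo-6-iodo-5,7,3',4'-tetra-O-benzyl-(+)-catechin F4. Selective iodine–magnesium exchange with i-PrMgCl·LiCl at low temperature (C–I exchanges before C–Br, the flanking benzyloxy groups chelate magnesium) gives the C6 arylmagnesium chloride of 3-O-acetyl-8-bromo-5,7,3',4'-tetra-O-benzyl-(+)-catechin F5, which is quenched with DMF to give 6.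

**Further compounds**

F1 | step 9 | 4β-(2-ethoxyethoxy)-5,7,3',4'-tetra-O-benzyl-(+)-catechin | c1ccccc1COc1cc(OCc2ccccc2)c2c(c1)O[C@H](c1ccc(OCc3ccccc3)c(OCc3ccccc3)c1)[C@@H](O)[C@H]2OCCOCC
F2 | step 9 | 3-O-acetyl-4β-(2-ethoxyethoxy)-5,7,3',4'-tetra-O-benzyl-(+)-catechin | c1ccccc1COc1cc(OCc2ccccc2)c2c(c1)O[C@H](c1ccc(OCc3ccccc3)c(OCc3ccccc3)c1)[C@@H](OC(C)=O)[C@H]2OCCOCC
F3 | step 5 | 4-(3-O-acetyl-8-bromo-5,7,3',4'-tetra-O-benzylcatechin-6-yl)-5,7-bis(benzyloxy)-2-phenyl-4H-1,3,2-benzodioxaborin | c1ccccc1B1Oc2cc(OCc3ccccc3)cc(OCc3ccccc3)c2C(O1)c1c(OCc3ccccc3)c(Br)c2c(c1OCc1ccccc1)C[C@H](OC(C)=O)[C@@H](c1ccc(OCc3ccccc3)c(OCc3ccccc3)c1)O2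
F4 | step 4 | 3-O-acetyl-8-bromo-6-iodo-5,7,3',4'-tetra-O-benzyl-(+)-catechin | c1ccccc1COc1c(I)c(OCc2ccccc2)c2c(c1Br)O[C@H](c1ccc(OCc3ccccc3)c(OCc3ccccc3)c1)[C@@H](OC(C)=O)C2
F5 | step 4 | C6 arylmagnesium chloride of 3-O-acetyl-8-bromo-5,7,3',4'-tetra-O-benzyl-(+)-catechin | c1ccccc1COc1c([Mg]Cl)c(OCc2ccccc2)c2c(c1Br)O[C@H](c1ccc(OCc3ccccc3)c(OCc3ccccc3)c1)[C@@H](OC(C)=O)C2
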